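All runs stem from a simulated flask for substances that don't exist, noise included.

4 questions lay before the meeting: which of the flasks east, south-west and north ends highest in target, and how much target each of them holds at the end.

- the flask that comes out highest in amount of target, in percent of the starting material charged, or "all alike" when all lie within 1.5 percentage points (east / south-west / north / all alike)
- target at the end, in percent of the starting material charged, east
- target at the end, in percent of the starting material charged, south-west
- target at the end, in percent of the starting material charged, north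

| flask | starting material | partner | protic impurity | remark | time |
|---|---|---|---|---|---|
| dusk | 46 mM | 2 equiv | 4.6 mM | run made earlier |  |
| autumn | 23 mM | 2 equiv | 4.6 mM | run made earlier |  |
| spring | 34 mM | 2 equiv | 4.6 mM | run made earlier |  |
| midnight | 46 mM | 1 equiv | 4.6 mM | run made earlier |  |
| east | 46 mM | 2.00 equiv (fed, over 4.0 h) | 4.60 mM | all else is in the flask from the start; the feed brings no volume worth counting | 5.0 h |
| south-west | 46 mM | 2.00 equiv | 4.60 mM | everything together at the start | 5.0 h |
| north | 46 mM (fed, over 4.0 h) | 2.00 equiv | 4.60 mM | all else is in the flask from the start; the feed brings no volume worth counting | 5.0 h |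

| run | time / h | target / % | starting material / % |
|---|---|---|---|
| dusk | 0.667 | 15.9 | 13.5 |
| dusk | 1.33 | 31.6 | 13.7 |
| dusk | 2.00 | 44.8 | 12.2 |
| dusk | 3.00 | 57.4 | 9.8 |
| dusk | 4.00 | 68.1 | 8.5 |
| dusk | 5.00 | 76.1 | 6.0 |
| autumn | 0.333 | 7.8 | 20.2 |
| autumn | 1.00 | 18.2 | 18.9 |
| autumn | 1.50 | 26.5 | 18.6 |
| autumn | 2.50 | 37.6 | 15.2 |
| autumn | 4.00 | 53.0 | 12.0 |
| autumn | 5.00 | 59.7 | 14.1 |
| autumn | 6.00 | 69.0 | 9.6 |
| spring | 0.833 | 17.3 | 15.8 |
| spring | 1.50 | 31.5 | 12.0 |
| spring | 2.50 | 46.8 | 12.5 |
| spring | 3.00 | 51.7 | 10.5 |
| spring | 4.00 | 63.4 | 11.3 |
| spring | 5.00 | 70.6 | 8.7 |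
| spring | 6.00 | 78.2 | 7.6 |
| midnight | 0.500 | 7.6 | 15.1 |
| midnight | 0.833 | 9.6 | 16.1 |
| midnight | 1.50 | 17.8 | 14.6 |
| midnight | 3.00 | 32.5 | 12.7 |
| midnight | 6.00 | 49.8 | 8.3 |

(each reading ± 1 percentage point)



Minutes. I, as secretary, proposed to carry one number. The first dusk reading, 15.9% target after 0.667 h at 2 equivalents of partner, gives, as a reading with its scatter, 0.119 h⁻¹: this is the partner clock, the fraction of the partner present that turns into target per hour, a pseudo-first-order constant. I tested it on the midnight run, where one equivalent of partner means that target equals partner used: the clock gives 51.0% after 6.00 h, and the reading there is 49.8%.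

I then took the late end. Run unchanged on dusk to 5.0 h, the clock gives 89.8%, more than the 76.1% read there, so in dusk it slows as the starting material reading sinks to 6.0%. South-west has the charge of dusk, so I took that dusk reading for south-west.

For east, with partner arriving over 4.0 h, the clock on what has arrived gives 58.8%, which lies below that dusk reading. For north I offered no figure.

The forecaster, reasoning from an unseen pool and a saturating rate, set east at 55%, lower than my figure, south-west at 76% and north at 60%, named south-west as highest, and concluded: “Having everything in at the start wins.”

The simulation gives east 56.5%, south-west 77.2% and north 61.4%, so south-west comes out highest.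

    2 starting material ⇌ resting dimer, settled at all times (K = 370 L mol⁻¹)
    starting material + partner → target (k = 20.0 L mol⁻¹ h⁻¹)
    starting material + protic impurity → quenched substrate (k = 9.80 L mol⁻¹ h⁻¹)
    starting material + target → side product (k = 0.110 L mol⁻¹ h⁻¹)

In east the clock leaves 70.6% of the partner charge at the end, and the flask holds 72%. South-west leads east by 21 percentage points, but with the binding into resting dimer, the resting state of starting material, taken away the lead is 7.1 points. The forecast's pick of south-west over east stands at 5.0 h but not at 50.0 h, where east at 95.9% and south-west at 96.8% lie within 1.5 points. On the neighbour of south-west charged with 0.500 equiv of partner, the clock leaves 55.2% of the partner and so gives 22.4% target; the computed flask gives 24.1%.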